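The earlier runs and the new flask come from a simulation with constants of no real substance; the scatter is artificial.

1.60 is the standing-time ratio H: the 20 min for which substrate stands in oak, divided by the mean time a portion stands in alder, 12.5 min.

| flask | substrate | gas | temperature | remark | time |
|---|---|---|---|---|---|
| eta | 0.065 M (in portions, 4) | 3.1 mM (held) | 25 °C | run made earlier; portions every 5.0 min |  |
| zeta | 0.11 M (in portions, 4) | 3.1 mM (held) | 40 °C | run made earlier; portions every 5.0 min |  |
| alder | 0.050 M (in portions, 4) | 3.1 mM (held) | 40 °C | the portions of substrate follow each other after 5.0 min, the first at the start | 20 min |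
| oak | 0.10 M | 3.1 mM | 40 °C | everything together at the start | 20 min |

| eta: time / min | eta: first product / % | zeta: time / min | zeta: first product / % |
|---|---|---|---|
| 3.00 | 3 | 1.50 | 2 |
| 5.00 | 0 | 2.50 | 3 |
| 8.00 | 3 | 4.00 | 6 |
| 15.0 | 17 | 8.00 | 12 |
| 25.0 | 28 | 12.0 | 19 |
| 40.0 | 42 | 20.0 | 38 |

(each reading ± 1.5 percentage points)

- the flask that ends with the higher amount of first product, in percent of the substrate charged, or "neither" when 2 percentage points or less lies between them (alder / oak / neither)
- final first product, as a percentage of the substrate charged, in alder
- final first product, as a percentage of the substrate charged, in oak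

- the numbers in the tables scatter by 1.5 percentage points (one standard deviation)

I turn the question round: what must be true for alder to beat oak? Conversion grows with the product of standing time and the pseudo-first-order constant k, the rate of making first product divided by c(substrate). To a first approximation, then, alder needs a k more than H times that of oak. The gas is held at 3.1 mM, far below the substrate in oak, and I balance its supply against its use: k can fall as c(substrate) rises. I read that fall from an early and a late window of the zeta run, which stand at different mean c(substrate):

early, to 8.00 min: c(substrate) = 31.2 mM, k = 0.0529 min⁻¹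

late, 12.0 min to 20.0 min: c(substrate) = 68.3 mM, k = 0.0382 min⁻¹

The ratio read is 1.38, less than H, though these readings scatter. I give oak the late k and each portion of alder the early k:

oak: 53.4%

alder: 46.1%

So I commit to oak. The forecast says oak, with 45% for alder and 52% for oak: “Oak is modestly ahead, but this is uncertain.”

The flasks give oak: 42.3% in alder and 48.5% in oak.

    coupling partner + first product → bis adduct (k = 7.90 L mol⁻¹ min⁻¹, Ea = 66.0 kJ mol⁻¹)
    coupling partner → decomposed reagent (k = 0.0260 min⁻¹, Ea = 105 kJ mol⁻¹)
    substrate + coupling partner → first product (k = 25.0 L mol⁻¹ min⁻¹, Ea = 60.0 kJ mol⁻¹)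
    coupling partner + bis adduct → tris adduct (k = 5.60 L mol⁻¹ min⁻¹, Ea = 54.0 kJ mol⁻¹)
    gas ⇌ coupling partner, rate k5*(csat - [coupling partner]) (kL = 2.30 min⁻¹)
    (constants at 40 °C)

The constant k is 25 L mol⁻¹ min⁻¹ times c(coupling partner). At 10.0 min that stands at 0.00255 M in alder and 0.00166 M in oak, a ratio of 1.54, below H. The neighbouring flask is oak with 0.025 M of substrate, its charge still given at the start, and it leaves 28% of its substrate against 44% in oak. From the logarithms of these two fractions, the mean k of the neighbouring flask stands 1.54 times that of oak, less than H, and the neighbouring flask ends with 56.8% first product.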